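Cuts, in retrosynthetic order: the eight O–alkyl bonds and one auxiliary C–Br bond; ring A (the 3,5-dihydroxyphenyl ring on the E-alkene) at its C1–C2 and C3–C4 bonds; the alkene C=C; the bond from the methine carbon to ring B (the central resorcinol ring); last the CH2–ring D bond.
Enabling feature: on ring A the alkene-bearing C1 and the oxygen-bearing C5 stand 1,3 to each other, just like C6 and C4 of a 4-methoxy-6-styryl-2-pyrone. Ring A C1, C6, C5, C4 are therefore pyrone C6, C5, C4, C3. Ring A C2 and the second oxygenated carbon C3 are the CH2 and the acetal carbon of 1,1-diethoxyethene, and pyrone O1–C2 leaves as carbon dioxide.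
Forward order: rings B, C and D are bought as arenes. Rings C and D are linked through a deoxybenzoin, and ring B is brought to the carbinol carbon by lithiation–borylation. The pyrone is attached to the ring B aldehyde by vinylogous aldol condensation, and ring A, the only ring that is built, closes last.
A 4-methoxy-6-styryl-2-pyrone alone is a poor acceptor diene, so pyrone C3 carries a bromine as a removable activator; it ends on ring A C4 and is taken off by bromine–lithium exchange.
Stereochemistry: the single (S)-centre comes from a catalyst-controlled ketone reduction to the (R)-carbinol. It is relayed by retentive borylation, an invertive 1,2-aryl shift and retentive protodeboronation; the E-alkene comes from thermodynamically controlled dehydration.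

Key step: step 10

Shorthand: ring C is the 2,4-dioxygenated ring on the methine, and ring D is the 3,5-dioxygenated ring on the CH2. Ar* = 5-[(1S)-1-(2,4-dimethoxyphenyl)-2-(3,5-dimethoxyphenyl)ethyl]-2,4-dimethoxyphenyl. At the stereocentre the CIP order is ring B > ring C > CH2 > H (or B), so the target SMILES reads as (S).

Step 1
Reactants: 1 5-bromo-2,4-dimethoxybenzaldehyde
Product: 2 2-(5-bromo-2,4-dimethoxyphenyl)-5,5-dimethyl-1,3-dioxane
Conditions: 2,2-dimethylpropane-1,3-diol, p-TsOH (cat), toluene, reflux, Dean–Stark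
Reagents that add atoms: 2,2-dimethylpropane-1,3-diol, OCC(C)(C)CO
Why: Acid-catalysed acetalisation with azeotropic removal of water masks the aldehyde as a cyclic acetal that tolerates the palladium, organolithium and fluoride steps ahead.

Step 2
Reactants: 2 2-(5-bromo-2,4-dimethoxyphenyl)-5,5-dimethyl-1,3-dioxane
Product: 3 2-[5-(5,5-dimethyl-1,3-dioxan-2-yl)-2,4-dimethoxyphenyl]-4,4,5,5-tetramethyl-1,3,2-dioxaborolane
Conditions: B2pin2, Pd(dppf)Cl2 (3 mol %), KOAc, 1,4-dioxane, 90 °C
Reagents that add atoms: bis(pinacolato)diboron, CC1(C)OB(OC1(C)C)B1OC(C)(C)C(C)(C)O1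
Why: Miyaura borylation of an aryl bromide runs under weakly basic conditions that leave the acetal and the methyl ethers alone.

Step 3
Reactants: 4 1-(2,4-dimethoxyphenyl)ethan-1-one; 5 1-bromo-3,5-dimethoxybenzene
Product: 6 1-(2,4-dimethoxyphenyl)-2-(3,5-dimethoxyphenyl)ethan-1-one
Conditions: Pd2(dba)3 (1 mol %), Xantphos (2.5 mol %), NaOtBu, THF, 70 °C
Reagents that add atoms: none
Why: Palladium-catalysed α-arylation of an aryl methyl ketone enolate is an established route to deoxybenzoins, and the wide-bite-angle ligand together with fast deprotonation of the more acidic product holds it at monoarylation.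

Step 4
Reactants: 6 1-(2,4-dimethoxyphenyl)-2-(3,5-dimethoxyphenyl)ethan-1-one
Product: 7 (1R)-1-(2,4-dimethoxyphenyl)-2-(3,5-dimethoxyphenyl)ethan-1-ol
Conditions: (S)-2-methyl-CBS-oxazaborolidine (10 mol %), BH3·SMe2, THF, −20 °C; then MeOH
Reagents that add atoms: none
Why: In this Corey–Bakshi–Shibata reduction the ketone binds to the catalyst boron with the bulky 2,4-dimethoxyphenyl group turned away from the B-methyl group and the benzyl arm in the small-group position, so the coordinated borane delivers hydride to the Si face and sets the (R)-carbinol centre.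

Step 5
Reactants: 7 (1R)-1-(2,4-dimethoxyphenyl)-2-(3,5-dimethoxyphenyl)ethan-1-ol
Product: 8 (1R)-1-(2,4-dimethoxyphenyl)-2-(3,5-dimethoxyphenyl)ethyl N,N-diisopropylcarbamate
Conditions: NaH, THF, 0 °C; iPr2NCOCl, 0 → 50 °C
Reagents that add atoms: N,N-diisopropylcarbamoyl chloride, CC(C)N(C(C)C)C(=O)Cl
Why: O-Carbamoylation of the sodium alkoxide touches only the O–H bond, so the (R)-configuration is kept while the directing and leaving group for the next step is installed under acid-free conditions.

Step 6
Reactants: 8 (1R)-1-(2,4-dimethoxyphenyl)-2-(3,5-dimethoxyphenyl)ethyl N,N-diisopropylcarbamate; 3 2-[5-(5,5-dimethyl-1,3-dioxan-2-yl)-2,4-dimethoxyphenyl]-4,4,5,5-tetramethyl-1,3,2-dioxaborolane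
Product: 11 2-{(1S)-1-(2,4-dimethoxyphenyl)-2-(3,5-dimethoxyphenyl)-1-[5-(5,5-dimethyl-1,3-dioxan-2-yl)-2,4-dimethoxyphenyl]ethyl}-4,4,5,5-tetramethyl-1,3,2-dioxaborolane, via lithiated carbamate 9 (not isolated), via lithium boronate complex 10 (not isolated)
Conditions: sBuLi, Et2O, −78 °C; then 3, −78 °C; then MgBr2 in MeOH, −78 °C → rt
Reagents that add atoms: none
Why: In this lithiation–borylation the carbamate-directed deprotonation gives a benzylic organolithium that is configurationally stable at −78 °C and captures the boronic ester with retention, and the anti-periplanar 1,2-shift of the ring B aryl group then expels the carbamate with inversion at carbon, so the (R)-carbamate is translated into the (S)-tertiary boronic ester.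

Step 7
Reactants: 11 the (S)-tertiary boronic ester of step 6
Product: 13 5-[(1S)-1-(2,4-dimethoxyphenyl)-2-(3,5-dimethoxyphenyl)ethyl]-2,4-dimethoxybenzaldehyde (Ar*–CHO), via triarylethane acetal 12 (not isolated)
Conditions: CsF, H2O (1.1 equiv), 1,4-dioxane, 45 °C; then 1 M HCl, THF, rt
Reagents that add atoms: water, O
Why: Fluoride-promoted protodeboronation of tertiary diarylalkyl pinacol boronic esters replaces boron by hydrogen with retention of configuration, which fixes the (S)-methine, and the electron-rich aryl acetal is then hydrolysed by dilute acid in the same flask.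

Step 8
Reactants: 14 4-methoxy-6-methyl-2H-pyran-2-one
Product: 15 3-bromo-4-methoxy-6-methyl-2H-pyran-2-one
Conditions: NBS, MeCN, rt, dark
Reagents that add atoms: N-bromosuccinimide, O=C1CCC(=O)N1Br
Why: Electrophilic bromination under ionic conditions goes to C3, the nucleophilic β-carbon of the 4-methoxy enol ether, and it is done here because the electron-rich arenes of the later intermediates would compete for the bromine.

Step 9
Reactants: 13 Ar*–CHO; 15 3-bromo-4-methoxy-6-methyl-2H-pyran-2-one
Product: 16 3-bromo-4-methoxy-6-[(E)-2-Ar*-ethenyl]-2H-pyran-2-one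
Conditions: Mg(OMe)2, MeOH, reflux
Reagents that add atoms: none
Why: In this vinylogous aldol condensation Mg(OMe)2 reversibly deprotonates the C6 methyl group to the extended dienolate, which adds to the aldehyde, and E1cB loss of water gives the conjugated alkene as the more stable E isomer, as is known for 4-methoxy-6-styryl-2-pyrones.

Step 10
Reactants: 16 3-bromo-4-methoxy-6-[(E)-2-Ar*-ethenyl]-2H-pyran-2-one; 17 1,1-diethoxyethene
Product: 20 2-bromo-1-ethoxy-3-methoxy-5-[(E)-2-Ar*-ethenyl]benzene, via bridged lactone 18 (not isolated), via diethoxycyclohexadiene 19 (not isolated)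
Conditions: 17 (15 equiv), K2CO3 (acid scavenger, 5 mol %), mesitylene, sealed tube, 150 °C
Reagents that add atoms: none
Why: Proposed new method: the nucleophilic CH2 carbon of 17 attacks the electrophilic pyrone C6 while the acetal carbon bonds to C3 in an asynchronous inverse-electron-demand Diels–Alder addition across the ring diene C3=C4–C5=C6, the bridged lactone 18 then ejects its O1–C2 bridge as carbon dioxide by cycloreversion, and dihydroarene 19 loses ethanol by 1,2-elimination to give the benzene ring of 20. The closest known reaction type is the benzannulation of 2-pyrones bearing an acceptor at C3 or C5 with ketene acetals, supported by the known thermal additions of enol ethers to 3-bromo-2-pyrones, whereas a 4-alkoxy-6-alkenyl-2-pyrone has not been tried. The C3 bromine is there to offset the donor effect of the 4-methoxy and styryl groups, since it lowers the diene LUMO and stabilises the negative charge that builds on C3 in the transition state, and 17 is far more nucleophilic than the enol ethers that already add to bromopyrones. Ring A closes by intermolecular (4+2) cycloaddition in which both new ring bonds (C6–CH2 and C3–C(OEt)2) are made, four ring carbons coming from the pyrone and two from 17. The two bridgehead stereocentres of 18 arise without control and vanish on aromatisation, no lasting stereocentre is created, and the neutral medium leaves the (S)-methine and the E-alkene alone. The step needs the regiochemistry that puts ethoxy meta to the alkene, which the polarity match between the acetal CH2 and C6 secures, and it needs the ring diene to react instead of the exocyclic C5=C6–CH=CH diene, which is secured because only the ring adduct can leave irreversibly by loss of carbon dioxide.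

Step 11
Reactants: 20 2-bromo-1-ethoxy-3-methoxy-5-[(E)-2-Ar*-ethenyl]benzene
Product: 22 1-ethoxy-3-methoxy-5-[(E)-2-Ar*-ethenyl]benzene (heptamethyl monoethyl ether of the target), via aryllithium 21 (not isolated)
Conditions: nBuLi (1.1 equiv), THF, −78 °C, 10 min; then H2O
Reagents that add atoms: none
Why: Bromine–lithium exchange on the aryl bromide flanked by two alkoxy groups is much faster at −78 °C than deprotonation of the diarylmethine or addition to the stilbene, and protonation of the aryllithium removes the activating group.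

Step 12
Reactants: 22 1-ethoxy-3-methoxy-5-[(E)-2-Ar*-ethenyl]benzene
Product: 23 4-[(E)-2-(3,5-dihydroxyphenyl)ethenyl]-6-[(1S)-1-(2,4-dihydroxyphenyl)-2-(3,5-dihydroxyphenyl)ethyl]benzene-1,3-diol (CNP0376747.1)
Conditions: BBr3 (excess), CH2Cl2, −78 °C → rt; then H2O, 0 °C
Reagents that add atoms: none
Why: Lewis-acid ether cleavage with BBr3 (coordination of boron to oxygen, then bromide attack on the alkyl carbon) removes the seven methyl groups and the ethyl group alike without touching the alkene geometry or the stereocentre, as is routine for hydroxystilbenes.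

Compound list
1 | 5-bromo-2,4-dimethoxybenzaldehyde | COc1cc(OC)c(C=O)cc1Br | starting material
2 | 2-(5-bromo-2,4-dimethoxyphenyl)-5,5-dimethyl-1,3-dioxane | COc1cc(OC)c(C2OCC(C)(C)CO2)cc1Br | intermediate
3 | 2-[5-(5,5-dimethyl-1,3-dioxan-2-yl)-2,4-dimethoxyphenyl]-4,4,5,5-tetramethyl-1,3,2-dioxaborolane | COc1cc(OC)c(C2OCC(C)(C)CO2)cc1B1OC(C)(C)C(C)(C)O1 | intermediate
4 | 1-(2,4-dimethoxyphenyl)ethan-1-one | CC(=O)c1ccc(OC)cc1OC | starting material
5 | 1-bromo-3,5-dimethoxybenzene | COc1cc(Br)cc(OC)c1 | starting material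
6 | 1-(2,4-dimethoxyphenyl)-2-(3,5-dimethoxyphenyl)ethan-1-one | COc1ccc(C(=O)Cc2cc(OC)cc(OC)c2)c(OC)c1 | intermediate
7 | (1R)-1-(2,4-dimethoxyphenyl)-2-(3,5-dimethoxyphenyl)ethan-1-ol | COc1ccc([C@H](O)Cc2cc(OC)cc(OC)c2)c(OC)c1 | intermediate
8 | (1R)-1-(2,4-dimethoxyphenyl)-2-(3,5-dimethoxyphenyl)ethyl N,N-diisopropylcarbamate | COc1ccc([C@H](OC(=O)N(C(C)C)C(C)C)Cc2cc(OC)cc(OC)c2)c(OC)c1 | intermediate
9 | α-lithiated carbamate, lithium in the place of the carbinol hydrogen (retention) | COc1ccc([C@]([Li])(OC(=O)N(C(C)C)C(C)C)Cc2cc(OC)cc(OC)c2)c(OC)c1 | intermediate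
10 | lithium boronate complex of 9 and 3, boron in the place of lithium (retention) | [Li+].COc1ccc([C@]([B-]2(c3cc(C4OCC(C)(C)CO4)c(OC)cc3OC)OC(C)(C)C(C)(C)O2)(OC(=O)N(C(C)C)C(C)C)Cc2cc(OC)cc(OC)c2)c(OC)c1 | intermediate
11 | (S)-tertiary pinacol boronic ester bearing rings B (as acetal), C and the ring D benzyl group | COc1ccc([C@@](B2OC(C)(C)C(C)(C)O2)(c2cc(C3OCC(C)(C)CO3)c(OC)cc2OC)Cc2cc(OC)cc(OC)c2)c(OC)c1 | intermediate
12 | 2-{5-[(1S)-1-(2,4-dimethoxyphenyl)-2-(3,5-dimethoxyphenyl)ethyl]-2,4-dimethoxyphenyl}-5,5-dimethyl-1,3-dioxane | COc1ccc([C@@H](c2cc(C3OCC(C)(C)CO3)c(OC)cc2OC)Cc2cc(OC)cc(OC)c2)c(OC)c1 | intermediate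
13 | 5-[(1S)-1-(2,4-dimethoxyphenyl)-2-(3,5-dimethoxyphenyl)ethyl]-2,4-dimethoxybenzaldehyde | COc1ccc([C@@H](c2cc(C=O)c(OC)cc2OC)Cc2cc(OC)cc(OC)c2)c(OC)c1 | intermediate
14 | 4-methoxy-6-methyl-2H-pyran-2-one | COC1=CC(=O)OC(C)=C1 | starting material
15 | 3-bromo-4-methoxy-6-methyl-2H-pyran-2-one | COC1=C(Br)C(=O)OC(C)=C1 | intermediate
16 | 3-bromo-4-methoxy-6-[(E)-2-Ar*-ethenyl]-2H-pyran-2-one, (S) | COC1=C(Br)C(=O)OC(/C=C/c2cc([C@@H](Cc3cc(OC)cc(OC)c3)c3ccc(OC)cc3OC)c(OC)cc2OC)=C1 | intermediate
17 | 1,1-diethoxyethene | CCOC(=C)OCC | starting material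
18 | 4-bromo-8,8-diethoxy-5-methoxy-1-[(E)-2-Ar*-ethenyl]-2-oxabicyclo[2.2.2]oct-5-en-3-one, both bridgehead configurations | O=C1OC2(/C=C/c3cc([C@@H](Cc4cc(OC)cc(OC)c4)c4ccc(OC)cc4OC)c(OC)cc3OC)CC(OCC)(OCC)C1(Br)C(OC)=C2 | intermediate
19 | 1-bromo-6,6-diethoxy-2-methoxy-4-[(E)-2-Ar*-ethenyl]cyclohexa-1,3-diene | CCOC1(OCC)CC(/C=C/c2cc([C@@H](Cc3cc(OC)cc(OC)c3)c3ccc(OC)cc3OC)c(OC)cc2OC)=CC(OC)=C1Br | intermediate
20 | 2-bromo-1-ethoxy-3-methoxy-5-[(E)-2-Ar*-ethenyl]benzene, (S) | CCOc1cc(/C=C/c2cc([C@@H](Cc3cc(OC)cc(OC)c3)c3ccc(OC)cc3OC)c(OC)cc2OC)cc(OC)c1Br | intermediate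
21 | aryllithium from 20, lithium in the place of bromine | CCOc1cc(/C=C/c2cc([C@@H](Cc3cc(OC)cc(OC)c3)c3ccc(OC)cc3OC)c(OC)cc2OC)cc(OC)c1[Li] | intermediate
22 | 1-ethoxy-3-methoxy-5-[(E)-2-Ar*-ethenyl]benzene, (S) | CCOc1cc(OC)cc(/C=C/c2cc([C@@H](Cc3cc(OC)cc(OC)c3)c3ccc(OC)cc3OC)c(OC)cc2OC)c1 | intermediate
23 | 4-[(E)-2-(3,5-dihydroxyphenyl)ethenyl]-6-[(1S)-1-(2,4-dihydroxyphenyl)-2-(3,5-dihydroxyphenyl)ethyl]benzene-1,3-diol | Oc1cc(O)cc(/C=C/c2cc([C@@H](Cc3cc(O)cc(O)c3)c3ccc(O)cc3O)c(O)cc2O)c1 | target

Total step count: 12. Longest linear sequence: 9 steps (steps 3, 4, 5, 6, 7, 9, 10, 11, 12, from 4 and 5).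

Steps most likely to fail

**Step 10.** The cycloaddition may be too slow. The donors at C4 and C6 raise the LUMO of the diene even with the bromine in place, and at the temperature needed the ketene acetal may be lost to oligomerisation before it adds. The fallback uses known chemistry and gives up the pyrone route to ring A.
- It sets out from aldehyde 13.
- Horner–Wadsworth–Emmons olefination with commercial diethyl (3,5-dimethoxybenzyl)phosphonate (NaH, THF, 0 °C → rt) should give the E-configured (S)-octamethyl ether of the target F1.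
- BBr3 under the conditions of step 12 then cleaves all eight methyl ethers, so the fallback comes back to the route at 23.

**Step 6.** Both partners carry an ortho-methoxy group, so the boronate complex may form slowly or reversibly, and the released organolithium would racemise on warming. The very electron-rich benzylic C–O bond may also ionise before the aryl group migrates, which would erode stereospecificity. Ring lithiation may compete with benzylic deprotonation. The fallback avoids the tertiary boronic ester altogether.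
- It sets out from bromide 2.
- Commercial 2-(3,5-dimethoxyphenyl)ethanol is carbamoylated (NaH, iPr2NCOCl) to 2-(3,5-dimethoxyphenyl)ethyl N,N-diisopropylcarbamate F2.
- Asymmetric deprotonation with sBuLi/(+)-sparteine (Et2O, −78 °C), capture with commercial 2-(2,4-dimethoxyphenyl)-4,4,5,5-tetramethyl-1,3,2-dioxaborolane and 1,2-aryl migration on warming should give 2-[(1S)-1-(2,4-dimethoxyphenyl)-2-(3,5-dimethoxyphenyl)ethyl]-4,4,5,5-tetramethyl-1,3,2-dioxaborolane F3.
- A stereoretentive Suzuki–Miyaura coupling of this secondary benzylic boronic ester with 2 (Pd2(dba)3, PPh3, Ag2O, DME, 85 °C) comes back to the route at acetal 12.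
- Acetal 12 is hydrolysed as in the second half of step 7.

**Step 9.** Addition of the dienolate to the hindered, strongly deactivated aldehyde may be slow. Methoxide may meanwhile open the bromopyrone ring, or bromine may be transferred between pyrone anions. The fallback replaces the equilibrium condensation by an olefination.
- It sets out from 15.
- Wohl–Ziegler bromination (NBS, AIBN, PhCF3, reflux) gives 3-bromo-6-(bromomethyl)-4-methoxy-2H-pyran-2-one F4.
- A Michaelis–Arbuzov reaction with P(OEt)3 (120 °C) gives diethyl [(3-bromo-4-methoxy-2-oxo-2H-pyran-6-yl)methyl]phosphonate F5.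
- Horner–Wadsworth–Emmons reaction of F5 with 13 (LiHMDS, THF, −78 °C → rt) should give the E-alkene, so the fallback comes back to the route at 16.

Further compounds
F1 | step 10 | 1,3-dimethoxy-5-[(E)-2-Ar*-ethenyl]benzene, (S)-octamethyl ether of the target | COc1cc(OC)cc(/C=C/c2cc([C@@H](Cc3cc(OC)cc(OC)c3)c3ccc(OC)cc3OC)c(OC)cc2OC)c1
F2 | step 6 | 2-(3,5-dimethoxyphenyl)ethyl N,N-diisopropylcarbamate | COc1cc(CCOC(=O)N(C(C)C)C(C)C)cc(OC)c1
F3 | step 6 | 2-[(1S)-1-(2,4-dimethoxyphenyl)-2-(3,5-dimethoxyphenyl)ethyl]-4,4,5,5-tetramethyl-1,3,2-dioxaborolane | COc1ccc([C@@H](B2OC(C)(C)C(C)(C)O2)Cc2cc(OC)cc(OC)c2)c(OC)c1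
F4 | step 9 | 3-bromo-6-(bromomethyl)-4-methoxy-2H-pyran-2-one | COC1=C(Br)C(=O)OC(CBr)=C1
F5 | step 9 | diethyl [(3-bromo-4-methoxy-2-oxo-2H-pyran-6-yl)methyl]phosphonate | CCOP(=O)(CC1=CC(OC)=C(Br)C(=O)O1)OCC
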